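**Retrosynthetic overview**

1. Target 19 ⇒ amino alcohol 17: the C3–O ester bond (acid-mediated O-acylation) and the C5' silyl ether are handled last.
2. 17 ⇒ open-chain C18 2-amino-3-hydroxy-6,10-dione 13, in one flask and in the biogenetic order: ring A first (N–C8a ketimine), ring B second (C4a–C5 enamine aldol, loss of water). Hydrogenation of the flat 1-azadiene then sets C4a, C5 and C8a.
3. 13 ⇒ 1,2-dialkylcyclopentene 11: the 1,5-diketone is masked as a cyclopentene and released by ozonolysis.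
4. 11 ⇒ 3 + 6 + 7: two B-alkyl Suzuki couplings on 1,2-dibromocyclopentene.
5. 3 ⇒ Boc-D-alanine Weinreb amide 1 (vinyl Grignard, anti-reduction; sets C2 and C3). 6 ⇒ (R)-2-propyloxirane 4 (allyl Grignard; carries C5').

Assumption: ring locants (C2 … C8a) are those of decahydroquinoline, chain locants are those of the octadecane chain, and 1, 4 and 7 are bought.

**Route**

Step 1
Reactants: 1 tert-butyl N-[(2R)-1-[methoxy(methyl)amino]-1-oxopropan-2-yl]carbamate (Boc-D-alanine Weinreb amide)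
Product: 2 tert-butyl N-[(2R)-3-oxopent-4-en-2-yl]carbamate
Conditions: vinylMgBr (2.5 equiv), THF, −15 → 0 °C; inverse quench into cold 1 M HCl
Reagents that add atoms: vinylmagnesium bromide, C=C[Mg]Br
Why: Weinreb ketone synthesis; the chelated tetrahedral adduct stops at the ketone, the carbamate N–H is deprotonated first so the D-alanine stereocentre is not enolised, and the acidic inverse quench keeps MeNHOMe from adding to the enone.

Step 2
Reactants: 2 tert-butyl N-[(2R)-3-oxopent-4-en-2-yl]carbamate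
Product: 3 tert-butyl N-[(2R,3S)-3-hydroxypent-4-en-2-yl]carbamate
Conditions: LiAlH(OtBu)3 (2.2 equiv), EtOH, −78 °C; aq. citric acid
Reagents that add atoms: none
Why: Cram-chelate-controlled 1,2-reduction of an N-Boc α-amino ketone; hydride attacks the lithium-bridged carbamate/ketone chelate from the side of the small H, giving the anti (2R,3S) amino alcohol, and the minor syn isomer is removed by chromatography.

Step 3
Reactants: 4 (R)-2-propyloxirane
Product: 5 (4R)-oct-7-en-4-ol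
Conditions: allylMgBr (1.3 equiv), CuI (5 mol %), Et2O/THF, −30 → 0 °C; aq. NH4Cl
Reagents that add atoms: allylmagnesium bromide, C=CC[Mg]Br
Why: Copper-catalysed SN2 epoxide opening at the unsubstituted carbon; the stereocentre is not touched, so the R configuration of 4 becomes C5' of the target.

Step 4
Reactants: 5 (4R)-oct-7-en-4-ol
Product: 6 triisopropyl{[(4R)-oct-7-en-4-yl]oxy}silane
Conditions: TIPSOTf (1.3 equiv), 2,6-lutidine, CH2Cl2, 0 °C; aq. NaHCO3
Reagents that add atoms: triisopropylsilyl trifluoromethanesulfonate, CC(C)[Si](OS(=O)(=O)C(F)(F)F)(C(C)C)C(C)C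
Why: Silyl ether formation with a silyl triflate; TIPS has no arene to be hydrogenated, survives TFA, AcOH and the acidic acylation, and is removed by HF.

Step 5
Reactants: 3 tert-butyl N-[(2R,3S)-3-hydroxypent-4-en-2-yl]carbamate; 7 1,2-dibromocyclopent-1-ene (3 equiv)
Product: 9 tert-butyl N-[(2R,3S)-5-(2-bromocyclopent-1-en-1-yl)-3-hydroxypentan-2-yl]carbamate, via bis-borylated alkylborane 8 (not isolated)
Conditions: 9-BBN-H (2.3 equiv), THF, 0 °C → rt; then 7, PdCl2(dppf) (5 mol %), AsPh3, Cs2CO3, DMF/THF/H2O, rt → 40 °C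
Reagents that add atoms: none
Why: Anti-Markovnikov hydroboration (the hydroxyl is capped in situ as its borinate) followed by B-alkyl Suzuki–Miyaura coupling; the excess of 7 and the lower reactivity of the alkyl-substituted bromoalkene hold the reaction at mono-coupling, and no stereocentre is touched.

Step 6
Reactants: 6 triisopropyl{[(4R)-oct-7-en-4-yl]oxy}silane (1.6 equiv); 9 tert-butyl N-[(2R,3S)-5-(2-bromocyclopent-1-en-1-yl)-3-hydroxypentan-2-yl]carbamate
Product: 11 tert-butyl N-[(2R,3S)-3-hydroxy-5-{2-[(5R)-5-(triisopropylsilyloxy)octyl]cyclopent-1-en-1-yl}pentan-2-yl]carbamate, via B-alkyl-9-BBN 10 (not isolated)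
Conditions: 6, 9-BBN-H (1.7 equiv), THF, rt; then 9, Pd(OAc)2 (5 mol %), SPhos (10 mol %), 3 M aq. K3PO4, THF, 60 °C
Reagents that add atoms: none
Why: Second hydroboration/B-alkyl Suzuki–Miyaura coupling; the electron-rich biarylphosphine drives oxidative addition into the hindered 2-alkyl bromocyclopentene and gives the tetrasubstituted alkene that masks the 1,5-diketone.

Step 7
Reactants: 11 tert-butyl N-[(2R,3S)-3-hydroxy-5-{2-[(5R)-5-(triisopropylsilyloxy)octyl]cyclopent-1-en-1-yl}pentan-2-yl]carbamate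
Product: 13 tert-butyl N-[(2R,3S,15R)-3-hydroxy-6,10-dioxo-15-(triisopropylsilyloxy)octadecan-2-yl]carbamate, via secondary ozonide 12 (not isolated)
Conditions: O3, CH2Cl2, −78 °C; then PPh3, −78 °C → rt
Reagents that add atoms: ozone, [O-][O+]=O
Why: Ozonolysis (Criegee mechanism) of the only C=C bond with reductive work-up; cleaving the cyclopentene puts the two ketones at C6 and C10, three CH2 apart, and carbamate, alcohol and silyl ether are inert to ozone at −78 °C (13 equilibrates with its five-membered hemiketal, which is harmless).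

Step 8
Reactants: 13 tert-butyl N-[(2R,3S,15R)-3-hydroxy-6,10-dioxo-15-(triisopropylsilyloxy)octadecan-2-yl]carbamate
Product: 17 (2R,3S,4aR,5R,8aS)-2-methyl-5-[(5R)-5-(triisopropylsilyloxy)octyl]decahydroquinolin-3-ol, via aminium trifluoroacetate 14 (not isolated), via cyclic ketimine 15 (not isolated), via 1-azadiene 16 (not isolated)
Conditions: TFA/CH2Cl2 1:4, 0 °C, 1 h; evaporate; NaOAc (3 equiv), AcOH, 60 °C, argon (check for 16 by NMR); then PtO2 (10 mol %), H2 (4 atm), same flask, rt; aq. NaOH work-up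
Reagents that add atoms: none
Why: Proposed new method: after Boc removal the amine condenses with the only ketone that gives a six-membered ring (C6; ring A closes first as a Δ1-piperideine), its endocyclic enamine then attacks the C10 ketone in a 6-(enolendo)-exo-trig aldol (ring B) and loss of water gives the conjugated, flat 1-azadiene 16; the exocyclic enamine can reach only a four-membered ring and the ketone's own enols only a four-membered ring or a reversible spiro-Mannich adduct, so the amine decides which aldol regioisomer forms, the closest known chemistry being the cyclocondensation of 1,5-diketones with amines to hexahydroquinolines and the Stork enamine aldol; PtO2/H2 in AcOH then adds hydrogen to C8a=N and syn across C4a=C5 from the face opposite the C2 methyl group and on the side of the C3 hydroxyl (the cis-2,6 outcome usual for 2-substituted Δ1-piperideines, helped by hydroxyl anchoring), which sets 4aR, 5R and 8aS with H2, H4a, H5 and H8a all cis.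

Step 9
Reactants: 17 (2R,3S,4aR,5R,8aS)-2-methyl-5-[(5R)-5-(triisopropylsilyloxy)octyl]decahydroquinolin-3-ol
Product: 19 (2R,3S,4aR,5R,8aS)-5-[(5R)-5-hydroxyoctyl]-2-methyldecahydroquinolin-3-yl (2E)-oct-2-enoate, via silylated ester salt 18 (not isolated)
Conditions: (E)-oct-2-enoic acid (2 equiv), (COCl)2, cat. DMF, CH2Cl2, 0 °C → rt; add to 17, MsOH (1.5 equiv), CH2Cl2/TFA 9:1, rt; MeOH quench; then 48% aq. HF, MeCN, rt; aq. NaHCO3
Reagents that add atoms: (E)-oct-2-enoyl chloride, CCCCC/C=C/C(=O)Cl, made in the flask from (E)-oct-2-enoic acid, CCCCC/C=C/C(=O)O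
Why: Chemoselective O-acylation under acidic conditions; the hindered secondary amine is fully protonated and cannot be acylated, so the acid chloride esterifies the only free hydroxyl (C3, with retention), and HF then cleaves the TIPS ether without touching the enoate.

**Compound list**

1 | tert-butyl N-[(2R)-1-[methoxy(methyl)amino]-1-oxopropan-2-yl]carbamate | C[C@@H](NC(=O)OC(C)(C)C)C(=O)N(C)OC | starting material
2 | tert-butyl N-[(2R)-3-oxopent-4-en-2-yl]carbamate | C[C@@H](NC(=O)OC(C)(C)C)C(=O)C=C | intermediate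
3 | tert-butyl N-[(2R,3S)-3-hydroxypent-4-en-2-yl]carbamate | C[C@@H](NC(=O)OC(C)(C)C)[C@@H](O)C=C | intermediate
4 | (R)-2-propyloxirane | CCC[C@@H]1CO1 | starting material
5 | (4R)-oct-7-en-4-ol | C=CCC[C@H](O)CCC | intermediate
6 | triisopropyl{[(4R)-oct-7-en-4-yl]oxy}silane | C=CCC[C@H](O[Si](C(C)C)(C(C)C)C(C)C)CCC | intermediate
7 | 1,2-dibromocyclopent-1-ene | BrC1=C(Br)CCC1 | starting material
8 | tert-butyl N-[(2R,3S)-5-(9-borabicyclo[3.3.1]nonan-9-yl)-3-(9-borabicyclo[3.3.1]nonan-9-yloxy)pentan-2-yl]carbamate (not isolated) | C[C@@H](NC(=O)OC(C)(C)C)[C@@H](OB1C2CCCC1CCC2)CCB1C2CCCC1CCC2 | intermediate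
9 | tert-butyl N-[(2R,3S)-5-(2-bromocyclopent-1-en-1-yl)-3-hydroxypentan-2-yl]carbamate | C[C@@H](NC(=O)OC(C)(C)C)[C@@H](O)CCC1=C(Br)CCC1 | intermediate
10 | 9-[(5R)-5-(triisopropylsilyloxy)octyl]-9-borabicyclo[3.3.1]nonane (not isolated) | B1(CCCC[C@H](O[Si](C(C)C)(C(C)C)C(C)C)CCC)C2CCCC1CCC2 | intermediate
11 | tert-butyl N-[(2R,3S)-3-hydroxy-5-{2-[(5R)-5-(triisopropylsilyloxy)octyl]cyclopent-1-en-1-yl}pentan-2-yl]carbamate | C[C@@H](NC(=O)OC(C)(C)C)[C@@H](O)CCC1=C(CCCC[C@H](O[Si](C(C)C)(C(C)C)C(C)C)CCC)CCC1 | intermediate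
12 | secondary ozonide of 11: 1-[(3S,4R)-4-(tert-butoxycarbonylamino)-3-hydroxypentyl]-5-[(5R)-5-(triisopropylsilyloxy)octyl]-6,7,8-trioxabicyclo[3.2.1]octane, bridgehead epimers (not isolated) | C[C@@H](NC(=O)OC(C)(C)C)[C@@H](O)CCC12CCCC(CCCC[C@H](O[Si](C(C)C)(C(C)C)C(C)C)CCC)(OO1)O2 | intermediate
13 | tert-butyl N-[(2R,3S,15R)-3-hydroxy-6,10-dioxo-15-(triisopropylsilyloxy)octadecan-2-yl]carbamate | C[C@@H](NC(=O)OC(C)(C)C)[C@@H](O)CCC(=O)CCCC(=O)CCCC[C@H](O[Si](C(C)C)(C(C)C)C(C)C)CCC | intermediate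
14 | (2R,3S,15R)-3-hydroxy-6,10-dioxo-15-(triisopropylsilyloxy)octadecan-2-aminium trifluoroacetate (not isolated) | C[C@@H]([NH3+])[C@@H](O)CCC(=O)CCCC(=O)CCCC[C@H](O[Si](C(C)C)(C(C)C)C(C)C)CCC.[O-]C(=O)C(F)(F)F | intermediate
15 | (2R,3S)-2-methyl-6-[(9R)-4-oxo-9-(triisopropylsilyloxy)dodecyl]-2,3,4,5-tetrahydropyridin-3-ol (not isolated) | C[C@H]1N=C(CCCC(=O)CCCC[C@H](O[Si](C(C)C)(C(C)C)C(C)C)CCC)CC[C@@H]1O | intermediate
16 | (2R,3S)-2-methyl-5-[(5R)-5-(triisopropylsilyloxy)octyl]-2,3,4,6,7,8-hexahydroquinolin-3-ol (not isolated) | C[C@H]1N=C2CCCC(CCCC[C@H](O[Si](C(C)C)(C(C)C)C(C)C)CCC)=C2C[C@@H]1O | intermediate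
17 | (2R,3S,4aR,5R,8aS)-2-methyl-5-[(5R)-5-(triisopropylsilyloxy)octyl]decahydroquinolin-3-ol | O[C@H]1C[C@@H]2[C@H](CCCC[C@H](O[Si](C(C)C)(C(C)C)C(C)C)CCC)CCC[C@@H]2N[C@@H]1C | intermediate
18 | (2R,3S,4aR,5R,8aS)-2-methyl-5-[(5R)-5-(triisopropylsilyloxy)octyl]decahydroquinolin-1-ium-3-yl (2E)-oct-2-enoate methanesulfonate (not isolated) | CCCCC/C=C/C(=O)O[C@H]1C[C@@H]2[C@H](CCCC[C@H](O[Si](C(C)C)(C(C)C)C(C)C)CCC)CCC[C@@H]2[NH2+][C@@H]1C.CS(=O)(=O)[O-] | intermediate
19 | (2R,3S,4aR,5R,8aS)-5-[(5R)-5-hydroxyoctyl]-2-methyldecahydroquinolin-3-yl (2E)-oct-2-enoate | CCCCC/C=C/C(=O)O[C@H]1C[C@@H]2[C@H](CCCC[C@H](O)CCC)CCC[C@@H]2N[C@@H]1C | target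

**Step count**

Total steps: 9. Longest linear sequence: 7 (steps 1, 2, 5, 6, 7, 8, 9, from 1).

**Three steps most likely to fail, and fallbacks**

Step 6 (hindered B-alkyl coupling to the tetrasubstituted cyclopentene; the mono-coupling of step 5 carries a related risk). The fallback drops the cyclopentene linchpin and sets out from 3 and 6. Glutaryl dichloride and tributyl(vinyl)stannane (PdCl2(PPh3)2 cat., THF) give nona-1,8-diene-3,7-dione F1. Cross-metathesis of 6 with a fourfold excess of F1 (second-generation Hoveyda–Grubbs catalyst, RuCl2(H2IMes)(=CH-C6H4-2-OiPr), CH2Cl2, 40 °C) gives (8E,12R)-12-(triisopropylsilyloxy)pentadeca-1,8-diene-3,7-dione F2. A second cross-metathesis of F2 with 3 gives tert-butyl N-[(2R,3S,4E,11E,15R)-3-hydroxy-6,10-dioxo-15-(triisopropylsilyloxy)octadeca-4,11-dien-2-yl]carbamate F3. Hydrogenation (H2, Pd/C, EtOAc) saturates both enone C=C bonds and the route is rejoined at 13.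

Step 8 (ring B closure, and above all the facial selectivity of the one-flask hydrogenation over three new stereocentres). The fallback sets out from 13 and separates the reductions. The TFA and NaOAc/AcOH stages are run as before, but 16 is extracted and reduced with NaBH4 in MeOH at −40 °C; 1,2-hydride addition to the ketimine gives the 2,8a-cis allylic amine (2R,3S,8aS)-2-methyl-5-[(5R)-5-(triisopropylsilyloxy)octyl]-1,2,3,4,6,7,8,8a-octahydroquinolin-3-ol F4. Its HBF4 salt is then hydrogenated with [Ir(cod)(PCy3)(py)]PF6 in CH2Cl2, where the homoallylic C3 hydroxyl directs H2 onto its own face of the tetrasubstituted C4a=C5 bond. This returns to the route at 17.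

Step 9 (O- versus N-acylation, and survival of the TIPS ether in acid). The fallback sets out from 17 and protects nitrogen instead of protonating it. Boc2O (Et3N, MeOH, 50 °C) gives tert-butyl (2R,3S,4aR,5R,8aS)-3-hydroxy-2-methyl-5-[(5R)-5-(triisopropylsilyloxy)octyl]octahydroquinoline-1(2H)-carboxylate F5. Steglich esterification with (E)-oct-2-enoic acid (EDC·HCl, DMAP, CH2Cl2) gives tert-butyl (2R,3S,4aR,5R,8aS)-2-methyl-3-[(2E)-oct-2-enoyloxy]-5-[(5R)-5-(triisopropylsilyloxy)octyl]octahydroquinoline-1(2H)-carboxylate F6. TFA/CH2Cl2 followed by aq. HF/MeCN removes Boc and TIPS and arrives at 19.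

**Further compounds**

F1 | step 6 | nona-1,8-diene-3,7-dione | C=CC(=O)CCCC(=O)C=C
F2 | step 6 | (8E,12R)-12-(triisopropylsilyloxy)pentadeca-1,8-diene-3,7-dione | C=CC(=O)CCCC(=O)/C=C/CC[C@H](O[Si](C(C)C)(C(C)C)C(C)C)CCC
F3 | step 6 | tert-butyl N-[(2R,3S,4E,11E,15R)-3-hydroxy-6,10-dioxo-15-(triisopropylsilyloxy)octadeca-4,11-dien-2-yl]carbamate | C[C@@H](NC(=O)OC(C)(C)C)[C@@H](O)/C=C/C(=O)CCCC(=O)/C=C/CC[C@H](O[Si](C(C)C)(C(C)C)C(C)C)CCC
F4 | step 8 | (2R,3S,8aS)-2-methyl-5-[(5R)-5-(triisopropylsilyloxy)octyl]-1,2,3,4,6,7,8,8a-octahydroquinolin-3-ol | O[C@H]1CC2=C(CCCC[C@H](O[Si](C(C)C)(C(C)C)C(C)C)CCC)CCC[C@@H]2N[C@@H]1C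
F5 | step 9 | tert-butyl (2R,3S,4aR,5R,8aS)-3-hydroxy-2-methyl-5-[(5R)-5-(triisopropylsilyloxy)octyl]octahydroquinoline-1(2H)-carboxylate | O[C@H]1C[C@@H]2[C@H](CCCC[C@H](O[Si](C(C)C)(C(C)C)C(C)C)CCC)CCC[C@@H]2N(C(=O)OC(C)(C)C)[C@@H]1C
F6 | step 9 | tert-butyl (2R,3S,4aR,5R,8aS)-2-methyl-3-[(2E)-oct-2-enoyloxy]-5-[(5R)-5-(triisopropylsilyloxy)octyl]octahydroquinoline-1(2H)-carboxylate | CCCCC/C=C/C(=O)O[C@H]1C[C@@H]2[C@H](CCCC[C@H](O[Si](C(C)C)(C(C)C)C(C)C)CCC)CCC[C@@H]2N(C(=O)OC(C)(C)C)[C@@H]1C
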